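**Assumption (one line):** conjugate addition to the 6-acyloxy-pyranone 5 occurs anti to the C1 acyloxy group, and the spiro-epoxide in step 10 forms anti to the 7-OAc. Both are the configurations the target requires.

## Retrosynthetic overview
1. The last bond, C10–O(salicylate), comes from SN2 opening of the spiro-8,10-epoxide of valtrate (18) by salicylate. This leaves C8–OH with retention.
2. The dienyl enol ether (C3=C4–C5=C6) and the 11-isovalerate are revealed last from the ring-B ketone C4=O of the enone, via enol triflate, reductive carbonylation, reduction and acylation. The enone keeps C5=C6 electron-poor while C7 and C8 are oxidised.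
3. C7 (SeO2 allylic oxidation) and C8 (anti-to-OAc epoxidation of the exocyclic methylene) are set by substrate control on bicyclic enone 11. C9 is set by anti conjugate addition to the Achmatowicz acylal.
4. Ring order: the pyran ring B and C1 come first (Achmatowicz rearrangement of furfuryl alcohol, then Pd-catalysed dynamic kinetic asymmetric acyloxylation, DYKAT). Cyclopentene ring A comes second (conjugate addition, α-methylenation, ring-closing metathesis).

## Route

**Step 1**
Reactants: 1 furfuryl alcohol
Product: 2 6-hydroxy-2H-pyran-3(6H)-one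
Conditions: NBS, NaHCO3, NaOAc, THF/H2O, 0 °C
Reagents that add atoms: water (O)
Why: Achmatowicz oxidative ring expansion builds ring B and the C1 acetal carbon. The anomers interconvert, so no stereocentre is fixed.

**Step 2**
Reactants: 2
Product: 3 6-(tert-butoxycarbonyloxy)-2H-pyran-3(6H)-one
Conditions: Boc2O, cat. DMAP, CH2Cl2, –78 °C
Reagents that add atoms: di-tert-butyl dicarbonate, CC(C)(C)OC(=O)OC(=O)OC(C)(C)C
Why: O-acylation of the lactol gives an anomeric carbonate that Pd(0) can ionise.

**Step 3**
Reactants: 3, 4 isovaleric acid
Product: 5 (6S)-6-(isovaleroyloxy)-2H-pyran-3(6H)-one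
Conditions: Pd2(dba)3·CHCl3 (2.5 mol %), Trost ligand (7.5 mol %, enantiomer chosen to give 6S), THF, rt
Reagents that add atoms: none
Why: Proposed new method: Pd(0) ionises both anomers of 3 to oxocarbenium-type η3-allyls (C6–C5=C4 of the pyranone) that must interconvert. The chiral ligand then differentiates the faces at C6 for carboxylate capture, so the racemate funnels to one acylal. The closest known reactions are O'Doherty Pd-catalysed glycosylation of Boc-pyranones and Trost Pd-DYKAT with carboxylate nucleophiles. This sets C1.

**Step 4**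
Reactants: 6 2,3-dibromopropene, 7 vinylmagnesium bromide
Product: 8 2-bromopenta-1,4-diene
Conditions: cat. CuI, THF, –20 °C
Reagents that add atoms: none
Why: Cu-catalysed SN2 coupling at the allylic bromide leaves the vinyl bromide intact.

**Step 5**
Reactants: 5, 8
Product: 9 (5,6-trans)-4-(dimethylaminomethyl)-5-(penta-1,4-dien-2-yl)-6-isovaleroyloxytetrahydropyran-3-one (the C4 epimers are not distinguished)
Conditions: (a) 8, Mg, THF, 35 °C; (b) CuBr·SMe2, –78 °C, then 5; (c) Me2N+=CH2 I–, –78 → 0 °C
Reagents that add atoms: Eschenmoser's salt, C=[N+](C)C.[I-]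
Why: Cuprate 1,4-addition is anti to the pseudo-axial anomeric acyloxy group, which sets C9 with H9 cis to C1–OiVal as in the target. This is a three-component conjugate addition/Mannich trapping, and the enolate is regiospecific at C5.

**Step 6**
Reactants: 9
Product: 10 5,6-trans α-methylene ketone (C5=CH2)
Conditions: MeI, CH2Cl2, rt; then DBU, 0 °C
Reagents that add atoms: none (the methyl leaves with the amine)
Why: Hofmann-type elimination of the Mannich methiodide gives the α-methylene ketone needed for ring closure.

**Step 7**
Reactants: 10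
Product: 11 bicyclic enone (C4=O, C5=C6, C8=CH2, 1S-OiVal, 9R-H)
Conditions: Hoveyda–Grubbs II (5 mol %), toluene (5 mM), 60 °C
Reagents that add atoms: none
Why: Ring-closing metathesis between the α-methylene ketone and the terminal vinyl group closes cyclopentene ring A and expels ethylene. The hindered 1,1-disubstituted exocyclic alkene cannot form a strain-free ring and is left untouched.

**Step 8**
Reactants: 11
Product: 12 (7S)-hydroxy enone
Conditions: SeO2 (0.6 equiv), TBHP, CH2Cl2, rt
Reagents that add atoms: selenium dioxide, O=[Se]=O
Why: Riley/Guillemonat SeO2 ene–[2,3] oxidation (as in β-pinene to pinocarveol) oxidises the doubly allylic C7H2 next to the exocyclic alkene. The reagent approaches the convex H9 face, giving 7-OH cis to H9 and trans to C1.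

**Step 9**
Reactants: 12
Product: 13 7-acetate
Conditions: Ac2O, pyridine, cat. DMAP, CH2Cl2, 0 °C
Reagents that add atoms: acetic anhydride, CC(=O)OC(C)=O
Why: Simple acetylation installs 7-OAc.

**Step 10**
Reactants: 13
Product: 14 spiro-8,10-epoxide (O anti to 7-OAc)
Conditions: DMDO, acetone/CH2Cl2, –20 → 0 °C
Reagents that add atoms: dimethyldioxirane, CC1(C)OO1
Why: Electrophilic epoxidation is chemoselective for the electron-rich exocyclic alkene over the enone. It occurs anti to the adjacent allylic acetate, giving 8-O trans to 7-OAc and C10 cis to it, which sets C8.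

**Step 11**
Reactants: 14
Product: 15 dienyl enol triflate (C3=C4–OTf)
Conditions: KHMDS, THF, –78 °C; then PhNTf2, –78 → 0 °C
Reagents that add atoms: N-phenyl-bis(trifluoromethanesulfonimide), O=S(=O)(C(F)(F)F)N(c1ccccc1)S(=O)(=O)C(F)(F)F
Why: Kinetic α′-deprotonation at the oxygen-activated C3–H gives the α-alkoxy enolate, which is trapped as the enol triflate. No stereocentre is touched.

**Step 12**
Reactants: 15
Product: 16 dienal (C4–CHO, C3=C4, C5=C6)
Conditions: Pd(PPh3)4 (5 mol %), LiCl, Bu3SnH (syringe pump), CO (1 atm), THF, 50 °C
Reagents that add atoms: carbon monoxide, [C-]#[O+]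
Why: Stille–Scott Pd-catalysed reductive carbonylation of the vinyl triflate installs C11 at aldehyde level and forms the push–pull dienyl enol ether.

**Step 13**
Reactants: 16
Product: 17 11-hydroxy diene
Conditions: NaBH4, CeCl3·7H2O, MeOH/CH2Cl2, –78 °C
Reagents that add atoms: none (hydride only)
Why: Luche 1,2-reduction of the enal gives the primary allylic alcohol without touching the esters or the epoxide.

**Step 14**
Reactants: 17
Product: 18 valtrate-type 11-isovalerate with the 8,10-epoxide (C22H30O8)
Conditions: isovaleryl chloride, pyridine, cat. DMAP, CH2Cl2, 0 °C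
Reagents that add atoms: isovaleryl chloride, CC(C)CC(=O)Cl
Why: Acylation of the primary allylic alcohol installs the 11-isovalerate under mild, non-acidic conditions.

**Step 15**
Reactants: 18, 19 salicylic acid
Product: 20 target
Conditions: Cs2CO3 (0.5 equiv), DMF, 50 °C, 16 h
Reagents that add atoms: none (salicylic acid is reactant 19)
Why: Cesium salicylate opens the spiro-epoxide by SN2 at the unhindered CH2 (C10) under basic conditions that spare the dienyl enol ether acylal. This gives the 10-salicylate and the tertiary 8-OH with retention.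

## Compound list
1 | furfuryl alcohol | OCc1ccco1 | starting material
2 | 6-hydroxy-2H-pyran-3(6H)-one | O=C1COC(O)C=C1 | intermediate
3 | 6-(Boc-oxy)-2H-pyran-3(6H)-one | O=C1COC(OC(=O)OC(C)(C)C)C=C1 | intermediate
4 | isovaleric acid | CC(C)CC(=O)O | starting material
5 | (6S)-6-(isovaleroyloxy)-2H-pyran-3(6H)-one | O=C1CO[C@@H](OC(=O)CC(C)C)C=C1 | intermediate
6 | 2,3-dibromopropene | BrCC(Br)=C | starting material
7 | vinylmagnesium bromide | C=C[Mg]Br | starting material
8 | 2-bromopenta-1,4-diene | C=CCC(Br)=C | intermediate
9 | Mannich conjugate adduct (5,6-trans) | O=C1CO[C@@H](OC(=O)CC(C)C)[C@H](C(=C)CC=C)C1CN(C)C | intermediate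
10 | α-methylene ketone | O=C1CO[C@@H](OC(=O)CC(C)C)[C@H](C(=C)CC=C)C1=C | intermediate
11 | bicyclic enone with exocyclic methylene | O=C1CO[C@@H](OC(=O)CC(C)C)[C@@H]2C(=C)CC=C12 | intermediate
12 | 7-hydroxy enone | O=C1CO[C@@H](OC(=O)CC(C)C)[C@@H]2C(=C)[C@@H](O)C=C12 | intermediate
13 | 7-acetoxy enone | O=C1CO[C@@H](OC(=O)CC(C)C)[C@@H]2C(=C)[C@@H](OC(C)=O)C=C12 | intermediate
14 | spiro-8,10-epoxy 7-acetoxy enone | O=C1CO[C@@H](OC(=O)CC(C)C)[C@@H]2[C@@]3(CO3)[C@@H](OC(C)=O)C=C12 | intermediate
15 | dienyl enol triflate | FC(F)(F)S(=O)(=O)OC1=CO[C@@H](OC(=O)CC(C)C)[C@@H]2[C@@]3(CO3)[C@@H](OC(C)=O)C=C12 | intermediate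
16 | 11-oxo dienal | O=CC1=CO[C@@H](OC(=O)CC(C)C)[C@@H]2[C@@]3(CO3)[C@@H](OC(C)=O)C=C12 | intermediate
17 | 11-hydroxy diene epoxide | OCC1=CO[C@@H](OC(=O)CC(C)C)[C@@H]2[C@@]3(CO3)[C@@H](OC(C)=O)C=C12 | intermediate
18 | valtrate-type diisovalerate epoxide | CC(C)CC(=O)OCC1=CO[C@@H](OC(=O)CC(C)C)[C@@H]2[C@@]3(CO3)[C@@H](OC(C)=O)C=C12 | intermediate
19 | salicylic acid | OC(=O)c1ccccc1O | starting material
20 | target | CC(=O)O[C@H]1C=C2C(COC(=O)CC(C)C)=CO[C@@H](OC(=O)CC(C)C)[C@@H]2[C@@]1(O)COC(=O)c1ccccc1O | target

## Totals
Total steps: 15, of which step 4 is a parallel fragment preparation. Longest linear sequence: 14 steps (1 → 2 → 3 → 5 → 9 → 10 → 11 → 12 → 13 → 14 → 15 → 16 → 17 → 18 → 20).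

## Three steps most likely to fail
1. **Step 3 (Pd-DYKAT acyloxylation).** The carboxylate may attack poorly or with low ee.
   Fallback: acylate 2 directly with isovaleryl chloride to give racemic 5. Use an enantioenriched C7-oxygenated nucleophile instead, the alkenyl Grignard from (S)-2-bromo-1,4-pentadien-3-ol TBS ether (from Sharpless kinetic resolution of the racemic bromodivinylcarbinol). Separate the two diastereomeric conjugate adducts. The chirality then comes from the nucleophile and step 8 is no longer needed.
2. **Step 8 (SeO2 at C7).** The oxidant may instead do Riley oxidation at C3H2, over-oxidise to the dienone, or approach from the wrong face.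
   Fallback: generate the cross-conjugated silyl dienol ether of 11 and oxidise γ (C7) with DMDO or a Davis oxaziridine from the convex face. This does not involve the exocyclic alkene.
3. **Step 10 (facial selectivity of the epoxidation).** The reagent may attack syn to 7-OAc, or the bottom face may be shielded by the C1 acylal.
   Fallback: oxidise 12 to the dienone and reduce it with Luche conditions to the 7-epimeric allylic alcohol. Do a hydroxyl-directed syn-epoxidation (VO(acac)2, TBHP) to place O on the α face. Then invert C7 by Mitsunobu with AcOH to give 7β-OAc with 8α-O.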